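## Retrosynthetic overview

- Carbocycle locants: C1 (CH–aryl), C2=C3 (C3 methyl), C4, C5, C6 (quaternary: methyl and styryl). The last bond made is styryl–aryl, by Heck coupling of a C6 vinyl group with 8-iodo-7-methoxycoumarin. Before that, the coumarin pyranone on the C1 aryl ring is closed on a free phenol.
- Enabling feature: the ring alkene C2=C3 lies between sp3 C1 and C4, which are joined on the far side by C6–C5. With C5=C6 unsaturated the ring is a cyclohexa-1,4-diene, i.e. propyne (C2, C3, CH3) plus the diene C1=C6–C5=C4. The phenolic oxygen ortho to C1 and a carboxyl carbon on C6 can close a six-membered lactone, so this diene is a 3-vinylcoumarin with the aryl group locked "outside".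
- Key step: enantioselective cobalt-catalysed [4+2] cycloaddition of that vinylcoumarin with propyne forms C1–C2 and C3–C4 and sets the C1 stereocentre.
- The temporary lactone then restores the oxidation level: hydride adds at C5 and the lactone enolate is C-methylated at C6 (cis ring fusion, so aryl is cis to the carboxyl carbon). Reduction and methylenation turn the carboxyl carbon into the C6 vinyl group and free the phenol.
- Ring order: temporary pyranone, then carbocycle, then (temporary pyranone opened) coumarin pyranone on the C1 aryl; the second coumarin is brought in intact.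

Key step: step 2

Assumption: the sense of induction of the chiral cobalt catalyst cannot be predicted with confidence; the chiraphos [2,3-bis(diphenylphosphino)butane] antipode that gives the (10aS) adduct is to be fixed in the first run.

## Route

Step 1
Reactants: 1 2-hydroxy-6-methoxybenzaldehyde; 2 but-3-enoic acid
Product: 4 3-ethenyl-5-methoxy-2H-chromen-2-one, via aryl but-3-enoate 3 (not isolated)
Conditions: DCC, DMAP (cat.), CH2Cl2, 0 °C to rt; then Cs2CO3 (0.2 equiv), rt
Reagents that add atoms: none
Why: Steglich esterification of the phenol followed by intramolecular Knoevenagel condensation of the doubly activated α-methylene onto the ortho aldehyde should give the 3-vinylcoumarin, as in the standard route from salicylaldehydes and activated acetic acids to 3-substituted coumarins.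

Step 2
Reactants: 4 3-ethenyl-5-methoxy-2H-chromen-2-one; 5 propyne
Product: 6 (10aS)-1-methoxy-9-methyl-8,10a-dihydro-6H-benzo[c]chromen-6-one
Conditions: propyne (3 equiv), CoBr2(chiraphos) (10 mol %; the ligand antipode that gives the 10aS adduct), Zn dust (20 mol %), ZnI2 (20 mol %), CH2Cl2, rt, sealed tube
Reagents that add atoms: none
Why: Proposed new method: zinc reduces the cobalt dibromide complex to monovalent cobalt, which binds the s-cis diene C4=C3–CH=CH2 of 4 and propyne, couples coumarin C4 with the alkyne CH by oxidative cyclisation to an allyl/vinyl cobaltacycle, and then joins the vinyl CH2 terminus to the methyl-bearing alkyne carbon by reductive elimination, so both new ring bonds form in one catalytic turnover. The closest known reaction type is the CoBr2(dppe)/Zn/ZnI2-catalysed [4+2] cycloaddition of 1,3-dienes with unactivated terminal alkynes to cyclohexa-1,4-dienes; new here are the vinylcoumarin diene and a chiral dppe analogue to make the reaction enantioselective. The carbocycle closes in an intermolecular [4+2] mode, the six-membered ring being completed by C–C reductive elimination at cobalt, and the temporary lactone ring is untouched. The only new stereocentre, C10a, is controlled by the chiral bisphosphine, which decides which face of the flat, lactone-locked diene lies on cobalt. The step needs regioselectivity (methyl at C9, "para" to C6a), which is the normal preference of bisphosphine–cobalt catalysts for 2-substituted dienes and is reinforced because the unsubstituted alkyne carbon goes to the aryl-bearing diene terminus; the lactone holds the aryl group outside the s-cis diene, and the product is no longer a diene and cannot react again.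

Step 3
Reactants: 6 (10aS)-1-methoxy-9-methyl-8,10a-dihydro-6H-benzo[c]chromen-6-one
Product: 8 (6aS,10aS)-1-methoxy-6a,9-dimethyl-6a,7,8,10a-tetrahydro-6H-benzo[c]chromen-6-one, via lithium enolate 7 (not isolated)
Conditions: LiBH(s-Bu)3 (1.05 equiv), THF, −78 °C; then MeI, DMPU, −78 to −20 °C
Reagents that add atoms: iodomethane (CI)
Why: Conjugate reduction–enolate alkylation: the bulky hydride should add 1,4 to the alkylidene aryl lactone, and the lactone enolate should be C-methylated on the face of H-10a, anti to the C10a–C10 bond, giving the cis ring fusion and so fixing the quaternary centre relative to C10a.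

Step 4
Reactants: 8 (6aS,10aS)-1-methoxy-6a,9-dimethyl-6a,7,8,10a-tetrahydro-6H-benzo[c]chromen-6-one
Product: 9 (6aS,10aS)-1-methoxy-6a,9-dimethyl-6a,7,8,10a-tetrahydro-6H-benzo[c]chromen-6-ol (both C6 epimers)
Conditions: i-Bu2AlH (1.1 equiv), toluene, −78 °C; aq. potassium sodium tartrate
Reagents that add atoms: none
Why: Partial hydride reduction of a lactone to the lactol should be clean at low temperature, the lactone being the only carbonyl group in the molecule.

Step 5
Reactants: 9 (6aS,10aS)-1-methoxy-6a,9-dimethyl-6a,7,8,10a-tetrahydro-6H-benzo[c]chromen-6-ol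
Product: 11 2-[(1R,6R)-6-ethenyl-3,6-dimethylcyclohex-2-en-1-yl]-3-methoxyphenol, via open hydroxy aldehyde 10 (not isolated)
Conditions: Ph3PCH3Br (3.5 equiv), KOt-Bu (3.5 equiv), THF, 0 to 40 °C
Reagents that add atoms: methyltriphenylphosphonium bromide (C[P+](c1ccccc1)(c1ccccc1)c1ccccc1.[Br-])
Why: Wittig methylenation of the lactol through its open aldehyde form should give the C6 vinyl group and free the phenol, and the aldehyde has no α-hydrogen, so the quaternary centre cannot epimerise.

Step 6
Reactants: 11 2-[(1R,6R)-6-ethenyl-3,6-dimethylcyclohex-2-en-1-yl]-3-methoxyphenol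
Product: 12 3-[(1R,6R)-6-ethenyl-3,6-dimethylcyclohex-2-en-1-yl]-2-hydroxy-4-methoxybenzaldehyde
Conditions: MgCl2, Et3N, (CH2O)n, THF, reflux
Reagents that add atoms: paraformaldehyde, as formaldehyde (C=O)
Why: Magnesium phenoxide-directed ortho-formylation should deliver the formyl group to the only free position ortho to the hydroxyl group, which is also para to the methoxy group.

Step 7
Reactants: 12 3-[(1R,6R)-6-ethenyl-3,6-dimethylcyclohex-2-en-1-yl]-2-hydroxy-4-methoxybenzaldehyde
Product: 14 8-[(1R,6R)-6-ethenyl-3,6-dimethylcyclohex-2-en-1-yl]-7-methoxy-2H-chromen-2-one, via acyl ylide 13 (not isolated)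
Conditions: Ph3P=C=C=O (1.3 equiv), toluene, 90 °C
Reagents that add atoms: (triphenylphosphoranylidene)ketene (O=C=C=P(c1ccccc1)(c1ccccc1)c1ccccc1)
Why: The phenol should add to the ketene carbon to give an ester-stabilised ylide, which closes the pyranone by intramolecular Wittig reaction with the ortho aldehyde, the ring enforcing the cis alkene.

Step 8
Reactants: 15 7-hydroxy-2H-chromen-2-one
Product: 16 7-hydroxy-8-iodo-2H-chromen-2-one
Conditions: I2, KI, aq. NH3, rt
Reagents that add atoms: iodine (II)
Why: Electrophilic aromatic iodination of the phenoxide should take place at C8, the position between the hydroxyl group and the ring oxygen, which is the usual regiochemistry under iodine–ammonia conditions.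

Step 9
Reactants: 16 7-hydroxy-8-iodo-2H-chromen-2-one
Product: 17 8-iodo-7-methoxy-2H-chromen-2-one
Conditions: MeI, K2CO3, acetone, reflux
Reagents that add atoms: iodomethane (CI)
Why: Williamson O-methylation of the phenol under mild carbonate conditions should leave the lactone intact.

Step 10
Reactants: 14 8-[(1R,6R)-6-ethenyl-3,6-dimethylcyclohex-2-en-1-yl]-7-methoxy-2H-chromen-2-one; 17 8-iodo-7-methoxy-2H-chromen-2-one
Product: 18 8-[(1R,6R)-6-[(E)-2-(7-methoxy-2-oxo-2H-chromen-8-yl)ethenyl]-3,6-dimethylcyclohex-2-en-1-yl]-7-methoxy-2H-chromen-2-one (target)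
Conditions: Pd(OAc)2 (10 mol %), P(o-tol)3 (20 mol %), NaOAc, Bu4NBr, DMF, 90 °C
Reagents that add atoms: none
Why: Mizoroki–Heck reaction: the aryl group should add to the terminal vinyl carbon, and syn β-hydride elimination can only occur from the new benzylic CH2 because C6 is quaternary, which gives the (E)-styryl unit without touching the ring stereocentres.

## Compound list

1 | 2-hydroxy-6-methoxybenzaldehyde | COc1cccc(O)c1C=O | starting material
2 | but-3-enoic acid | C=CCC(=O)O | starting material
3 | 2-formyl-3-methoxyphenyl but-3-enoate | C=CCC(=O)Oc1cccc(OC)c1C=O | intermediate (not isolated)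
4 | 3-ethenyl-5-methoxy-2H-chromen-2-one | C=CC1=Cc2c(OC)cccc2OC1=O | intermediate
5 | propyne | CC#C | starting material
6 | (10aS)-1-methoxy-9-methyl-8,10a-dihydro-6H-benzo[c]chromen-6-one | COc1cccc2OC(=O)C3=CCC(C)=C[C@H]3c12 | intermediate
7 | lithium enolate (C6-olate, C6=C6a) of (10aS)-1-methoxy-9-methyl-6a,7,8,10a-tetrahydro-6H-benzo[c]chromen-6-one | [Li+].COc1cccc2OC([O-])=C3CCC(C)=C[C@H]3c12 | intermediate (not isolated)
8 | (6aS,10aS)-1-methoxy-6a,9-dimethyl-6a,7,8,10a-tetrahydro-6H-benzo[c]chromen-6-one | COc1cccc2OC(=O)[C@@]3(C)CCC(C)=C[C@H]3c12 | intermediate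
9 | (6aS,10aS)-1-methoxy-6a,9-dimethyl-6a,7,8,10a-tetrahydro-6H-benzo[c]chromen-6-ol (both C6 epimers) | COc1cccc2OC(O)[C@@]3(C)CCC(C)=C[C@H]3c12 | intermediate
10 | (1S,2S)-2-(2-hydroxy-6-methoxyphenyl)-1,4-dimethylcyclohex-3-ene-1-carbaldehyde | O=C[C@@]1(C)CCC(C)=C[C@H]1c1c(OC)cccc1O | intermediate (not isolated)
11 | 2-[(1R,6R)-6-ethenyl-3,6-dimethylcyclohex-2-en-1-yl]-3-methoxyphenol | C=C[C@@]1(C)CCC(C)=C[C@H]1c1c(OC)cccc1O | intermediate
12 | 3-[(1R,6R)-6-ethenyl-3,6-dimethylcyclohex-2-en-1-yl]-2-hydroxy-4-methoxybenzaldehyde | C=C[C@@]1(C)CCC(C)=C[C@H]1c1c(OC)ccc(C=O)c1O | intermediate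
13 | 2-[(1R,6R)-6-ethenyl-3,6-dimethylcyclohex-2-en-1-yl]-6-formyl-3-methoxyphenyl (triphenylphosphoranylidene)acetate | C=C[C@@]1(C)CCC(C)=C[C@H]1c1c(OC)ccc(C=O)c1OC(=O)C=P(c1ccccc1)(c1ccccc1)c1ccccc1 | intermediate (not isolated)
14 | 8-[(1R,6R)-6-ethenyl-3,6-dimethylcyclohex-2-en-1-yl]-7-methoxy-2H-chromen-2-one | C=C[C@@]1(C)CCC(C)=C[C@H]1c1c(OC)ccc2ccc(=O)oc12 | intermediate
15 | 7-hydroxy-2H-chromen-2-one | O=c1ccc2ccc(O)cc2o1 | starting material
16 | 7-hydroxy-8-iodo-2H-chromen-2-one | O=c1ccc2ccc(O)c(I)c2o1 | intermediate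
17 | 8-iodo-7-methoxy-2H-chromen-2-one | COc1ccc2ccc(=O)oc2c1I | intermediate
18 | 8-[(1R,6R)-6-[(E)-2-(7-methoxy-2-oxo-2H-chromen-8-yl)ethenyl]-3,6-dimethylcyclohex-2-en-1-yl]-7-methoxy-2H-chromen-2-one | COc1ccc2ccc(=O)oc2c1/C=C/[C@@]1(C)CCC(C)=C[C@H]1c1c(OC)ccc2ccc(=O)oc12 | target

## Step count and risks

Total steps: 10. Longest linear sequence: 8 (steps 1 to 7 and 10); steps 8 and 9 prepare the coupling partner 17.

**Step 2 (Proposed new method).** The chiral cobalt catalyst may discriminate the two diene faces poorly, or the more hindered chiral ligand may slow the cycloaddition so that alkyne trimerisation takes over. The fallback uses known chemistry and sets out from 4. Cycloaddition with the achiral catalyst CoBr2(dppe)/Zn/ZnI2 (dppe = 1,2-bis(diphenylphosphino)ethane) in CH2Cl2 should give racemic 1-methoxy-9-methyl-8,10a-dihydro-6H-benzo[c]chromen-6-one F1. The conditions of step 3 should convert it to racemic cis-1-methoxy-6a,9-dimethyl-6a,7,8,10a-tetrahydro-6H-benzo[c]chromen-6-one F2. Aminolysis of the aryl lactone with (R)-1-phenylethylamine (neat, 60 °C) should give two diastereomeric hydroxy amides, to be separated by chromatography or crystallisation. The wanted one, (1S,2S)-2-(2-hydroxy-6-methoxyphenyl)-1,4-dimethyl-N-[(1R)-1-phenylethyl]cyclohex-3-ene-1-carboxamide F3, is relactonised in warm acetic acid; the cis phenol and the α-quaternary amide are predisposed to close. The fallback returns to the route at 8.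

**Step 3.** The hydride reagent may act as a base and move the C6a=C7 double bond into the pyranone ring, which erases C10a; it may also attack the lactone carbonyl, or the methylation may show incomplete facial control. The fallback sets out from 6 and separates the two events. Neutral conjugate reduction with [(Ph3P)CuH]6 in benzene at rt should give, after work-up, (10aR)-1-methoxy-9-methyl-6a,7,8,10a-tetrahydro-6H-benzo[c]chromen-6-one F4 (C6a epimers), which is isolated. Deprotonation with LiN(SiMe3)2 in THF at −78 °C and methylation with MeI then form the cis-fused lactone. The fallback returns at 8.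

**Step 10.** Migratory insertion between the neopentyl-type alkene and the doubly ortho-substituted arylpalladium species may be slow, leading to catalyst decomposition, reduction of 17 or arylation at a coumarin C3–C4 bond. The fallback sets out from 9 and makes the styryl unit by olefination and Suzuki–Miyaura coupling.
- Boron variant of the Takai olefination on the open aldehyde form (CrCl2, Cl2CHBpin, LiI, THF, rt) should give 2-[(1R,6R)-3,6-dimethyl-6-[(E)-2-(4,4,5,5-tetramethyl-1,3,2-dioxaborolan-2-yl)ethenyl]cyclohex-2-en-1-yl]-3-methoxyphenol F5.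
- Coupling with 17 (Pd(OAc)2, 2-dicyclohexylphosphino-2',6'-dimethoxybiphenyl, K3PO4, THF–H2O, 60 °C) should give 8-[(E)-2-[(1R,2R)-2-(2-hydroxy-6-methoxyphenyl)-1,4-dimethylcyclohex-3-en-1-yl]ethenyl]-7-methoxy-2H-chromen-2-one F6.
- The conditions of step 6 should give 2-hydroxy-4-methoxy-3-[(1R,6R)-6-[(E)-2-(7-methoxy-2-oxo-2H-chromen-8-yl)ethenyl]-3,6-dimethylcyclohex-2-en-1-yl]benzaldehyde F7.
- The conditions of step 7 close the second pyranone, and the fallback returns at 18.

## Further compounds

F1 | step 2 | racemic 1-methoxy-9-methyl-8,10a-dihydro-6H-benzo[c]chromen-6-one | COc1cccc2OC(=O)C3=CCC(C)=CC3c12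
F2 | step 2 | racemic cis-1-methoxy-6a,9-dimethyl-6a,7,8,10a-tetrahydro-6H-benzo[c]chromen-6-one | COc1cccc2OC(=O)C3(C)CCC(C)=CC3c12
F3 | step 2 | (1S,2S)-2-(2-hydroxy-6-methoxyphenyl)-1,4-dimethyl-N-[(1R)-1-phenylethyl]cyclohex-3-ene-1-carboxamide | C[C@@H](NC(=O)[C@@]1(C)CCC(C)=C[C@H]1c2c(OC)cccc2O)c3ccccc3
F4 | step 3 | (10aR)-1-methoxy-9-methyl-6a,7,8,10a-tetrahydro-6H-benzo[c]chromen-6-one (C6a epimers) | COc1cccc2OC(=O)C3CCC(C)=C[C@H]3c12
F5 | step 10 | 2-[(1R,6R)-3,6-dimethyl-6-[(E)-2-(4,4,5,5-tetramethyl-1,3,2-dioxaborolan-2-yl)ethenyl]cyclohex-2-en-1-yl]-3-methoxyphenol | CC1(C)OB(/C=C/[C@@]2(C)CCC(C)=C[C@H]2c3c(OC)cccc3O)OC1(C)C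
F6 | step 10 | 8-[(E)-2-[(1R,2R)-2-(2-hydroxy-6-methoxyphenyl)-1,4-dimethylcyclohex-3-en-1-yl]ethenyl]-7-methoxy-2H-chromen-2-one | COc1ccc2ccc(=O)oc2c1/C=C/[C@@]1(C)CCC(C)=C[C@H]1c1c(OC)cccc1O
F7 | step 10 | 2-hydroxy-4-methoxy-3-[(1R,6R)-6-[(E)-2-(7-methoxy-2-oxo-2H-chromen-8-yl)ethenyl]-3,6-dimethylcyclohex-2-en-1-yl]benzaldehyde | COc1ccc2ccc(=O)oc2c1/C=C/[C@@]1(C)CCC(C)=C[C@H]1c1c(OC)ccc(C=O)c1O
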